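## Retrosynthetic overview

1. Target ⇒ O-demethylation (LiCl) and dioxolane hydrolysis of an (E)-5-ylidene methyl tetronate. The E enol-ether olefin comes from photo-isomerisation of the Z isomer, which comes from dehydration of a 5-(1-hydroxyalkyl)tetronate.
2. Key C–C bond (tetronate C5 to side-chain C1′) ⇒ intermolecular aldol of lithiated 4-methoxy-3-methylfuran-2(5H)-one with the (S)-2-methyl C20 aldehyde, whose furyl ketone is masked as a dioxolane.
3. Aldehyde ⇒ 3-furyllithium on a Weinreb amide; two Johnson–Claisen rearrangements (E-trisubstituted olefin, 1,1-disubstituted olefin); B-alkyl Suzuki coupling of 2-bromoallyl alcohol with silylated (S)-2-methylpent-4-en-1-ol (Evans allylation).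
4. Rings: the butenolide (tetronate) ring is built first from ethyl 2-methylacetoacetate; the furan is bought as 3-bromofuran; the dioxolane is a temporary ring (on in step 13, off in step 19).

Assumption: the SMILES is taken literally, i.e. (S) at the methyl-bearing carbon, E at the chain trisubstituted olefin, and E at the exocyclic enol-ether olefin (side chain trans to the ring oxygen, cis to C4–OH).

## Route

Step 1
Reactants: 1 ethyl 2-methyl-3-oxobutanoate (ethyl 2-methylacetoacetate)
Product: 4 3-methyltetronic acid (4-hydroxy-3-methylfuran-2(5H)-one), via ethyl 2-bromo-2-methyl-3-oxobutanoate 2 (not isolated), via ethyl 4-bromo-2-methyl-3-oxobutanoate 3 (not isolated)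
Conditions: Br2 (1.0 equiv), CHCl3, 0 °C → rt, 16 h; evaporate; neat, 125 °C, 3 h
Reagents that add atoms: none
Why: α-Bromination, HBr-promoted bromine shift to the γ-carbon and thermal lactonisation with loss of bromoethane is the classical tetronic acid synthesis; no stereocentre is formed.

Step 2
Reactants: 4 3-methyltetronic acid
Product: 5 4-methoxy-3-methylfuran-2(5H)-one
Conditions: Me2SO4 (1.1 equiv), K2CO3, acetone, reflux, 4 h
Reagents that add atoms: dimethyl sulfate, COS(=O)(=O)OC
Why: O-Alkylation of the vinylogous acid with a hard methylating agent gives the 4-methyl ether (vinylogous ester).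

Step 3
Reactants: 6 (R)-4-benzyl-3-propanoyloxazolidin-2-one; 7 allyl bromide
Product: 9 (R)-4-benzyl-3-[(S)-2-methylpent-4-enoyl]oxazolidin-2-one, via sodium imide (Z)-enolate 8 (not isolated)
Conditions: NaN(SiMe3)2 (1.1 equiv), THF, −78 °C, 45 min; then 7 (3 equiv), −78 → −40 °C
Reagents that add atoms: none
Why: Evans asymmetric alkylation; the chelated (Z)-enolate is allylated on the face opposite the benzyl group, which sets the (S) methyl-bearing stereocentre (minor diastereomer removed by chromatography).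

Step 4
Reactants: 9 (R)-4-benzyl-3-[(S)-2-methylpent-4-enoyl]oxazolidin-2-one
Product: 10 (S)-2-methylpent-4-en-1-ol
Conditions: LiBH4 (1.2 equiv), H2O (1.1 equiv), Et2O, 0 °C; aq. NaOH work-up, careful distillation (volatile)
Reagents that add atoms: none
Why: Hydride reduction cleaves the imide to the primary alcohol without touching the α-stereocentre and returns the auxiliary.

Step 5
Reactants: 10 (S)-2-methylpent-4-en-1-ol
Product: 11 (S)-tert-butyl[(2-methylpent-4-en-1-yl)oxy]diphenylsilane
Conditions: TBDPSCl (1.1 equiv), imidazole (2 equiv), CH2Cl2, 0 °C → rt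
Reagents that add atoms: tert-butyl(chloro)diphenylsilane (TBDPSCl), CC(C)(C)[Si](Cl)(c1ccccc1)c1ccccc1
Why: Silylation gives an ether that survives the acidic 140 °C Claisen steps, hydride, Grignard and organolithium reagents.

Step 6
Reactants: 11 (S)-tert-butyl[(2-methylpent-4-en-1-yl)oxy]diphenylsilane; 12 2-bromoprop-2-en-1-ol
Product: 14 (S)-7-(tert-butyldiphenylsilyloxy)-6-methyl-2-methylideneheptan-1-ol, via B-alkyl-9-BBN borane 13 (not isolated)
Conditions: 9-BBN (1.3 equiv), THF, 0 °C → rt, 4 h; then 3 M aq. K3PO4, 12 (1.5 equiv), PdCl2(dppf) (5 mol %), DMF, rt → 50 °C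
Reagents that add atoms: none
Why: Anti-Markovnikov hydroboration followed by B-alkyl Suzuki–Miyaura coupling (zerovalent palladium inserts into the vinylic C–Br bond) joins the sp3 and sp2 carbons; the remote stereocentre is not involved.

Step 7
Reactants: 14 (S)-7-(tert-butyldiphenylsilyloxy)-6-methyl-2-methylideneheptan-1-ol; 15 triethyl orthoacetate
Product: 17 ethyl (S)-9-(tert-butyldiphenylsilyloxy)-8-methyl-4-methylidenenonanoate, via ketene acetal 16 (not isolated)
Conditions: 15 (8 equiv), EtCO2H (0.1 equiv), 140 °C, EtOH distilled off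
Reagents that add atoms: none
Why: Johnson–Claisen (orthoester Claisen) [3,3] rearrangement of the 2-substituted allyl alcohol gives the 1,1-disubstituted olefin and a two-carbon ester arm.

Step 8
Reactants: 17 ethyl (S)-9-(tert-butyldiphenylsilyloxy)-8-methyl-4-methylidenenonanoate
Product: 18 (S)-9-(tert-butyldiphenylsilyloxy)-8-methyl-4-methylidenenonanal
Conditions: iBu2AlH (1.1 equiv), CH2Cl2, −78 °C, 1 h; MeOH, then aq. potassium sodium tartrate
Reagents that add atoms: none
Why: Partial ester reduction stops at the aluminium hemiacetal at −78 °C and gives the aldehyde on work-up (any over-reduced alcohol is re-oxidised with Dess–Martin periodinane).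

Step 9
Reactants: 18 (S)-9-(tert-butyldiphenylsilyloxy)-8-methyl-4-methylidenenonanal; 19 isopropenylmagnesium bromide
Product: 20 (10S)-11-(tert-butyldiphenylsilyloxy)-2,10-dimethyl-6-methylideneundec-1-en-3-ol (both C3 epimers)
Conditions: CH2=C(CH3)MgBr (1.5 equiv), THF, −78 → 0 °C; aq. NH4Cl
Reagents that add atoms: none
Why: Grignard 1,2-addition; the new carbinol centre is uncontrolled, which is irrelevant because it is destroyed in step 10.

Step 10
Reactants: 20 (10S)-11-(tert-butyldiphenylsilyloxy)-2,10-dimethyl-6-methylideneundec-1-en-3-ol; 15 triethyl orthoacetate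
Product: 22 ethyl (4E,12S)-13-(tert-butyldiphenylsilyloxy)-4,12-dimethyl-8-methylidenetridec-4-enoate, via ketene acetal 21 (not isolated)
Conditions: 15 (8 equiv), EtCO2H (0.1 equiv), 140 °C, EtOH distilled off
Reagents that add atoms: none
Why: Johnson–Claisen rearrangement through a chair transition state with the chain equatorial gives the (E)-trisubstituted olefin (typically ≥ 95:5).

Step 11
Reactants: 22 ethyl (4E,12S)-13-(tert-butyldiphenylsilyloxy)-4,12-dimethyl-8-methylidenetridec-4-enoate
Product: 23 (4E,12S)-13-(tert-butyldiphenylsilyloxy)-N-methoxy-N,4,12-trimethyl-8-methylidenetridec-4-enamide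
Conditions: MeNH(OMe)·HCl (2 equiv), iPrMgCl (4 equiv), THF, −20 → 0 °C
Reagents that add atoms: N,O-dimethylhydroxylamine hydrochloride, CNOC.Cl
Why: Aminolysis of the ester by the chloromagnesium amide (Weinreb amide formation) proceeds without touching olefins or silyl ether.

Step 12
Reactants: 23 the Weinreb amide; 24 3-bromofuran
Product: 26 (4E,12S)-13-(tert-butyldiphenylsilyloxy)-1-(furan-3-yl)-4,12-dimethyl-8-methylidenetridec-4-en-1-one, via 3-furyllithium 25 (not isolated)
Conditions: 24 (1.6 equiv), n-BuLi (1.5 equiv), THF, −78 °C, 30 min; then 23, −78 °C, 2 h; aq. NH4Cl at −78 °C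
Reagents that add atoms: none
Why: Bromine–lithium exchange (kept at −78 °C so the 3-lithio species does not isomerise) and Weinreb ketone synthesis; the chelated tetrahedral adduct prevents over-addition.

Step 13
Reactants: 26 the 3-furyl ketone
Product: 27 tert-butyl{[(2S,9E)-12-[2-(furan-3-yl)-1,3-dioxolan-2-yl]-2,10-dimethyl-6-methylidenedodec-9-en-1-yl]oxy}diphenylsilane
Conditions: (Me3SiOCH2)2 (3 equiv), Me3SiOTf (0.1 equiv), CH2Cl2, −78 → −20 °C; pyridine quench
Reagents that add atoms: 1,2-bis(trimethylsilyloxy)ethane, C[Si](C)(C)OCCO[Si](C)(C)C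
Why: Noyori ketalisation masks the ketone under aprotic low-temperature conditions that spare the furan and the 1,1-disubstituted olefin; this shields it from the enolate of step 16 and removes a triplet sensitiser before step 18.

Step 14
Reactants: 27 the silyl ether ketal
Product: 28 (2S,9E)-12-[2-(furan-3-yl)-1,3-dioxolan-2-yl]-2,10-dimethyl-6-methylidenedodec-9-en-1-ol
Conditions: Bu4NF (1.5 equiv), THF, rt
Reagents that add atoms: none
Why: Fluoride-mediated desilylation; the dioxolane is inert to fluoride.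

Step 15
Reactants: 28 the primary alcohol
Product: 29 (2S,9E)-12-[2-(furan-3-yl)-1,3-dioxolan-2-yl]-2,10-dimethyl-6-methylidenedodec-9-enal
Conditions: Dess–Martin periodinane (1.3 equiv), NaHCO3, CH2Cl2, 0 °C → rt; used crude at once
Reagents that add atoms: none
Why: Buffered Dess–Martin oxidation gives the α-branched aldehyde without epimerisation.

Step 16
Reactants: 5 4-methoxy-3-methylfuran-2(5H)-one; 29 the (S)-aldehyde
Product: 31 5-{(2S,9E)-12-[2-(furan-3-yl)-1,3-dioxolan-2-yl]-1-hydroxy-2,10-dimethyl-6-methylidenedodec-9-en-1-yl}-4-methoxy-3-methylfuran-2(5H)-one (all C5/C1′ diastereomers), via lithium 4-methoxy-3-methylfuran-2-olate 30 (not isolated)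
Conditions: 5 (1.4 equiv), LiN(iPr)2 (1.4 equiv), THF, −78 °C, 30 min; then 29, −78 °C, 45 min; aq. NH4Cl at −78 °C
Reagents that add atoms: none
Why: Intermolecular aldol addition of the lithium 2-oxidofuran (dienolate) through C5 to the aldehyde; the two new stereocentres are left uncontrolled because both are erased in step 17, and the (S) centre is untouched at −78 °C.

Step 17
Reactants: 31 the aldol adduct
Product: 33 (5Z)-5-{(2S,9E)-12-[2-(furan-3-yl)-1,3-dioxolan-2-yl]-2,10-dimethyl-6-methylidenedodec-9-en-1-ylidene}-4-methoxy-3-methylfuran-2(5H)-one, via mesylate 32 (not isolated)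
Conditions: MeSO2Cl (1.5 equiv), Et3N (3 equiv), CH2Cl2, 0 °C; then DBU (2.5 equiv), 0 °C → rt, short reaction time
Reagents that add atoms: none
Why: Mesylation and base-induced β-elimination (E1cB through the C5 carbanion) give the conjugated 5-ylidene tetronate, mainly as the thermodynamically preferred Z isomer (any E isomer is pooled with 34).

Step 18
Reactants: 33 the (Z)-ylidene tetronate
Product: 34 (5E)-5-{(2S,9E)-12-[2-(furan-3-yl)-1,3-dioxolan-2-yl]-2,10-dimethyl-6-methylidenedodec-9-en-1-ylidene}-4-methoxy-3-methylfuran-2(5H)-one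
Conditions: hν (300 nm, Pyrex), degassed MeCN (0.005 M), rt, to the photostationary state; chromatography, recovered 33 re-irradiated; 34 handled in the dark from here on
Reagents that add atoms: none
Why: Photochemical E/Z isomerisation of the dienoate chromophore gives a photostationary mixture from which the contra-thermodynamic E isomer is separated; the ketal, furan and isolated olefins do not absorb at this wavelength.

Step 19
Reactants: 34 the (E)-ylidene tetronate ketal
Product: 35 (5E)-5-[(2S,9E)-13-(furan-3-yl)-2,10-dimethyl-6-methylidene-13-oxotridec-9-en-1-ylidene]-4-methoxy-3-methylfuran-2(5H)-one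
Conditions: PPTS (0.3 equiv), acetone/H2O 9:1, rt → 40 °C, dark
Reagents that add atoms: water, O
Why: Mild acid-catalysed ketal hydrolysis (the aryl-type dioxolane ionises readily) regenerates the 3-furyl ketone without protonating the electron-poor dienol ether.

Step 20
Reactants: 35 the keto methyl tetronate
Product: 36 (5E)-5-[(2S,9E)-13-(furan-3-yl)-2,10-dimethyl-6-methylidene-13-oxotridec-9-en-1-ylidene]-4-hydroxy-3-methylfuran-2(5H)-one (target)
Conditions: LiCl (10 equiv), DMSO, 50 °C, dark; then cold 0.1 M HCl to pH 3, EtOAc extraction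
Reagents that add atoms: none
Why: SN2 demethylation of the vinylogous methyl ester by chloride (tetronate as leaving group) frees the tetronic acid under neutral conditions that leave the E olefin, the ketone and the stereocentre alone.

## Compound list

1 | ethyl 2-methyl-3-oxobutanoate | CCOC(=O)C(C)C(C)=O | starting material
2 | ethyl 2-bromo-2-methyl-3-oxobutanoate (racemic) | CCOC(=O)C(C)(Br)C(C)=O | intermediate
3 | ethyl 4-bromo-2-methyl-3-oxobutanoate (racemic) | CCOC(=O)C(C)C(=O)CBr | intermediate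
4 | 3-methyltetronic acid (4-hydroxy-3-methylfuran-2(5H)-one) | CC1=C(O)COC1=O | intermediate
5 | 4-methoxy-3-methylfuran-2(5H)-one | COC1=C(C)C(=O)OC1 | intermediate
6 | (R)-4-benzyl-3-propanoyloxazolidin-2-one | CCC(=O)N1[C@H](Cc2ccccc2)COC1=O | starting material
7 | allyl bromide | C=CCBr | starting material
8 | sodium (Z)-1-[(R)-4-benzyl-2-oxooxazolidin-3-yl]prop-1-en-1-olate | [Na+].C/C=C(\[O-])N1[C@H](Cc2ccccc2)COC1=O | intermediate
9 | (R)-4-benzyl-3-[(S)-2-methylpent-4-enoyl]oxazolidin-2-one | C=CC[C@H](C)C(=O)N1[C@H](Cc2ccccc2)COC1=O | intermediate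
10 | (S)-2-methylpent-4-en-1-ol | C=CC[C@H](C)CO | intermediate
11 | (S)-tert-butyl[(2-methylpent-4-en-1-yl)oxy]diphenylsilane | C=CC[C@H](C)CO[Si](c1ccccc1)(c1ccccc1)C(C)(C)C | intermediate
12 | 2-bromoprop-2-en-1-ol | C=C(Br)CO | starting material
13 | 9-[(S)-5-(tert-butyldiphenylsilyloxy)-4-methylpentyl]-9-borabicyclo[3.3.1]nonane | B1(CCC[C@H](C)CO[Si](c3ccccc3)(c3ccccc3)C(C)(C)C)C2CCCC1CCC2 | intermediate
14 | (S)-7-(tert-butyldiphenylsilyloxy)-6-methyl-2-methylideneheptan-1-ol | C=C(CO)CCC[C@H](C)CO[Si](c1ccccc1)(c1ccccc1)C(C)(C)C | intermediate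
15 | triethyl orthoacetate | CCOC(C)(OCC)OCC | starting material
16 | (S)-tert-butyl({6-[(1-ethoxyethenyloxy)methyl]-2-methylhept-6-en-1-yl}oxy)diphenylsilane (ketene acetal of 14) | C=C(OCC)OCC(=C)CCC[C@H](C)CO[Si](c1ccccc1)(c1ccccc1)C(C)(C)C | intermediate
17 | ethyl (S)-9-(tert-butyldiphenylsilyloxy)-8-methyl-4-methylidenenonanoate | CCOC(=O)CCC(=C)CCC[C@H](C)CO[Si](c1ccccc1)(c1ccccc1)C(C)(C)C | intermediate
18 | (S)-9-(tert-butyldiphenylsilyloxy)-8-methyl-4-methylidenenonanal | O=CCCC(=C)CCC[C@H](C)CO[Si](c1ccccc1)(c1ccccc1)C(C)(C)C | intermediate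
19 | isopropenylmagnesium bromide (THF solution) | C=C(C)[Mg]Br | starting material
20 | (10S)-11-(tert-butyldiphenylsilyloxy)-2,10-dimethyl-6-methylideneundec-1-en-3-ol (both C3 epimers) | C=C(C)C(O)CCC(=C)CCC[C@H](C)CO[Si](c1ccccc1)(c1ccccc1)C(C)(C)C | intermediate
21 | 1-ethoxyethenyl ether of 20 (ketene acetal) | C=C(OCC)OC(CCC(=C)CCC[C@H](C)CO[Si](c1ccccc1)(c1ccccc1)C(C)(C)C)C(C)=C | intermediate
22 | ethyl (4E,12S)-13-(tert-butyldiphenylsilyloxy)-4,12-dimethyl-8-methylidenetridec-4-enoate | CCOC(=O)CC/C(C)=C/CCC(=C)CCC[C@H](C)CO[Si](c1ccccc1)(c1ccccc1)C(C)(C)C | intermediate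
23 | (4E,12S)-13-(tert-butyldiphenylsilyloxy)-N-methoxy-N,4,12-trimethyl-8-methylidenetridec-4-enamide | CON(C)C(=O)CC/C(C)=C/CCC(=C)CCC[C@H](C)CO[Si](c1ccccc1)(c1ccccc1)C(C)(C)C | intermediate
24 | 3-bromofuran | Brc1ccoc1 | starting material
25 | 3-furyllithium | [Li]c1ccoc1 | intermediate
26 | (4E,12S)-13-(tert-butyldiphenylsilyloxy)-1-(furan-3-yl)-4,12-dimethyl-8-methylidenetridec-4-en-1-one | O=C(CC/C(C)=C/CCC(=C)CCC[C@H](C)CO[Si](c1ccccc1)(c1ccccc1)C(C)(C)C)c1ccoc1 | intermediate
27 | tert-butyl{[(2S,9E)-12-[2-(furan-3-yl)-1,3-dioxolan-2-yl]-2,10-dimethyl-6-methylidenedodec-9-en-1-yl]oxy}diphenylsilane | C=C(CC/C=C(\C)CCC1(c2ccoc2)OCCO1)CCC[C@H](C)CO[Si](c1ccccc1)(c1ccccc1)C(C)(C)C | intermediate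
28 | (2S,9E)-12-[2-(furan-3-yl)-1,3-dioxolan-2-yl]-2,10-dimethyl-6-methylidenedodec-9-en-1-ol | C=C(CC/C=C(\C)CCC1(c2ccoc2)OCCO1)CCC[C@H](C)CO | intermediate
29 | (2S,9E)-12-[2-(furan-3-yl)-1,3-dioxolan-2-yl]-2,10-dimethyl-6-methylidenedodec-9-enal | C=C(CC/C=C(\C)CCC1(c2ccoc2)OCCO1)CCC[C@H](C)C=O | intermediate
30 | lithium 4-methoxy-3-methylfuran-2-olate | [Li+].COc1coc([O-])c1C | intermediate
31 | 5-{(2S,9E)-12-[2-(furan-3-yl)-1,3-dioxolan-2-yl]-1-hydroxy-2,10-dimethyl-6-methylidenedodec-9-en-1-yl}-4-methoxy-3-methylfuran-2(5H)-one (mixture at C5 and C1′) | C=C(CC/C=C(\C)CCC1(c2ccoc2)OCCO1)CCC[C@H](C)C(O)C1OC(=O)C(C)=C1OC | intermediate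
32 | methanesulfonate of 31 (mixture at C5 and C1′) | C=C(CC/C=C(\C)CCC1(c2ccoc2)OCCO1)CCC[C@H](C)C(OS(C)(=O)=O)C1OC(=O)C(C)=C1OC | intermediate
33 | (5Z)-5-{(2S,9E)-12-[2-(furan-3-yl)-1,3-dioxolan-2-yl]-2,10-dimethyl-6-methylidenedodec-9-en-1-ylidene}-4-methoxy-3-methylfuran-2(5H)-one | C=C(CC/C=C(\C)CCC1(c2ccoc2)OCCO1)CCC[C@H](C)/C=C1\OC(=O)C(C)=C1OC | intermediate
34 | (5E)-5-{(2S,9E)-12-[2-(furan-3-yl)-1,3-dioxolan-2-yl]-2,10-dimethyl-6-methylidenedodec-9-en-1-ylidene}-4-methoxy-3-methylfuran-2(5H)-one | C=C(CC/C=C(\C)CCC1(c2ccoc2)OCCO1)CCC[C@H](C)/C=C1/OC(=O)C(C)=C1OC | intermediate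
35 | (5E)-5-[(2S,9E)-13-(furan-3-yl)-2,10-dimethyl-6-methylidene-13-oxotridec-9-en-1-ylidene]-4-methoxy-3-methylfuran-2(5H)-one | C=C(CC/C=C(\C)CCC(=O)c1ccoc1)CCC[C@H](C)/C=C1/OC(=O)C(C)=C1OC | intermediate
36 | (5E)-5-[(2S,9E)-13-(furan-3-yl)-2,10-dimethyl-6-methylidene-13-oxotridec-9-en-1-ylidene]-4-hydroxy-3-methylfuran-2(5H)-one | C=C(CC/C=C(\C)CCC(=O)c1ccoc1)CCC[C@H](C)/C=C1/OC(=O)C(C)=C1O | target

## Step count and risks

Total steps: 20. Longest linear sequence: 18 (steps 3 to 20, from 6 to 36); the tetronate 5 is made in 2 steps and enters at step 16.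

Steps most likely to fail:

Step 18 (photo-isomerisation). The photostationary state may be poor in the E isomer, or the dienoate may degrade on long irradiation. The fallback sets out from 31 and bypasses step 17. The two like-configured aldol diastereomers (5R,1′R and 5S,1′S) are separated from the unlike pair by chromatography and treated with Tf2O and pyridine in CH2Cl2 at −78 → 0 °C. The (5R,1′R)-configured triflate of 31 F1 and the (5S,1′S)-configured triflate of 31 F2 then undergo stereospecific anti E2 elimination (H-5 and the triflate antiperiplanar). This places the side chain cis to C4 and gives the E olefin directly, so the route is rejoined at 34. The share of usable material is set by the aldol diastereomer ratio.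

Step 16 (key aldol). The basic dienolate may enolise or epimerise the α-branched aldehyde, or the adduct may undergo retro-aldol before the quench. The fallback sets out from 5. Silylation with tert-butyldimethylsilyl triflate and Et3N gives tert-butyl[(4-methoxy-3-methylfuran-2-yl)oxy]dimethylsilane F3. F3 is added to 29 in a BF3·OEt2-promoted vinylogous Mukaiyama aldol in CH2Cl2 at −78 °C, with no base present and an Et3N quench at −78 °C to protect the dioxolane. Aqueous NaHCO3 work-up gives the same adduct, and the route is rejoined at 31.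

Step 6 (hydroboration and B-alkyl Suzuki coupling with the unprotected bromoallyl alcohol). The coupling may be slow, or protodeboronation may compete. The fallback sets out from 11. Hydroboration–oxidation (9-BBN; NaOH, H2O2) gives (S)-5-(tert-butyldiphenylsilyloxy)-4-methylpentan-1-ol F4. Iodination (I2, PPh3, imidazole) gives (S)-tert-butyl[(5-iodo-2-methylpentyl)oxy]diphenylsilane F5. Magnesium insertion in Et2O gives [(S)-5-(tert-butyldiphenylsilyloxy)-4-methylpentyl]magnesium iodide F6. F6 is added across propargyl alcohol (pre-deprotonated with EtMgBr) under CuI catalysis (10 mol %); this carbomagnesiation places the alkyl group on the internal carbon and after hydrolysis rejoins the route at 14.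

## Further compounds

F1 | step 18 | (5R)-5-{(1R,2S,9E)-12-[2-(furan-3-yl)-1,3-dioxolan-2-yl]-2,10-dimethyl-6-methylidene-1-(trifluoromethanesulfonyloxy)dodec-9-en-1-yl}-4-methoxy-3-methylfuran-2(5H)-one | C=C(CC/C=C(\C)CCC1(c2ccoc2)OCCO1)CCC[C@H](C)[C@@H](OS(=O)(=O)C(F)(F)F)[C@H]1OC(=O)C(C)=C1OC
F2 | step 18 | (5S)-5-{(1S,2S,9E)-12-[2-(furan-3-yl)-1,3-dioxolan-2-yl]-2,10-dimethyl-6-methylidene-1-(trifluoromethanesulfonyloxy)dodec-9-en-1-yl}-4-methoxy-3-methylfuran-2(5H)-one | C=C(CC/C=C(\C)CCC1(c2ccoc2)OCCO1)CCC[C@H](C)[C@H](OS(=O)(=O)C(F)(F)F)[C@@H]1OC(=O)C(C)=C1OC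
F3 | step 16 | tert-butyl[(4-methoxy-3-methylfuran-2-yl)oxy]dimethylsilane | COc1coc(O[Si](C)(C)C(C)(C)C)c1C
F4 | step 6 | (S)-5-(tert-butyldiphenylsilyloxy)-4-methylpentan-1-ol | OCCC[C@H](C)CO[Si](c1ccccc1)(c1ccccc1)C(C)(C)C
F5 | step 6 | (S)-tert-butyl[(5-iodo-2-methylpentyl)oxy]diphenylsilane | ICCC[C@H](C)CO[Si](c1ccccc1)(c1ccccc1)C(C)(C)C
F6 | step 6 | [(S)-5-(tert-butyldiphenylsilyloxy)-4-methylpentyl]magnesium iodide | I[Mg]CCC[C@H](C)CO[Si](c1ccccc1)(c1ccccc1)C(C)(C)C
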